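Ring A of the chromone is made last. A preformed 4-pyranone already supplies O-1, C-2, C-3, C-4, C-4a and C-8a, and C-5 to C-8 are annulated onto its C-4a–C-8a bond. The target's 5,7-dioxygenation with hydrogen at C-6 and C-8 is the pattern of a ketene–siloxyalkyne benzannulation. One photothermal operation turns a diazoacetyl group and triisopropylsiloxyacetylene into the fused arene, forming four C–C bonds and placing the C-5 hydroxyl beside C-4=O and a silyl ether at C-7. The precursor is the fully benzylated (R)-ketone whose Cα carries a 6-diazoacetyl-4-pyranon-3-yl group, assembled by palladium coupling of a comenic acid triflate with a β,β-diaryl ketone and resolved before the annulation.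

Key step: step 10

Assumption: Cα–H is acidic enough that any enolate-based coupling leaves it racemic, so Cα is resolved afterwards, its configuration is assigned by X-ray or ECD analysis, and no base is used from then on.

Step 1
Reactants: 1 2',4',6'-trihydroxyacetophenone
Product: 2 1-[2,4,6-tris(benzyloxy)phenyl]ethan-1-one
Conditions: BnBr (3.5 equiv), K2CO3, DMF, 80 °C
Reagents that add atoms: benzyl bromide, BrCc1ccccc1
Why: Williamson etherification of all three phenols, with excess carbonate and heat in DMF so that the hydrogen-bonded ortho hydroxyls are alkylated as well.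

Step 2
Reactants: 2 1-[2,4,6-tris(benzyloxy)phenyl]ethan-1-one, 3 4-(benzyloxy)benzaldehyde
Product: 4 (E)-3-[4-(benzyloxy)phenyl]-1-[2,4,6-tris(benzyloxy)phenyl]prop-2-en-1-one
Conditions: KOH, EtOH/THF, 25 °C
Reagents that add atoms: none
Why: Claisen–Schmidt aldol condensation between a ketone that enolises only at its methyl group and a non-enolisable aldehyde, with dehydration giving the conjugated (E)-enone.

Step 3
Reactants: 4 (E)-3-[4-(benzyloxy)phenyl]-1-[2,4,6-tris(benzyloxy)phenyl]prop-2-en-1-one, 5 [4-(benzyloxy)phenyl]boronic acid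
Product: 6 3,3-bis[4-(benzyloxy)phenyl]-1-[2,4,6-tris(benzyloxy)phenyl]propan-1-one
Conditions: [Rh(cod)Cl]2 (3 mol%), KOH, dioxane/H2O, 60 °C
Reagents that add atoms: none
Why: Hayashi–Miyaura rhodium-catalysed 1,4-addition, in which the aryl–rhodium species inserts the enone and the resulting enolate is protonated by water; the carbonyl between two ortho benzyloxy groups is shielded from 1,2-addition and no stereocenter arises because the two aryl groups at C-3 are identical.

Step 4
Reactants: 7 comenic acid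
Product: 8 methyl 5-hydroxy-4-oxo-4H-pyran-2-carboxylate
Conditions: MeOH, H2SO4 (cat.), reflux
Reagents that add atoms: methanol, CO
Why: Fischer esterification of the carboxylic acid, which leaves the enolic 5-hydroxyl free.

Step 5
Reactants: 8 methyl 5-hydroxy-4-oxo-4H-pyran-2-carboxylate
Product: 9 methyl 4-oxo-5-[(trifluoromethanesulfonyl)oxy]-4H-pyran-2-carboxylate
Conditions: Tf2O, pyridine, CH2Cl2, 0 °C
Reagents that add atoms: trifluoromethanesulfonic anhydride, O=S(=O)(OS(=O)(=O)C(F)(F)F)C(F)(F)F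
Why: O-sulfonylation of the acidic enolic hydroxyl, giving a pyranonyl triflate that is ready for oxidative addition.

Step 6
Reactants: 6 3,3-bis[4-(benzyloxy)phenyl]-1-[2,4,6-tris(benzyloxy)phenyl]propan-1-one, 9 methyl 4-oxo-5-[(trifluoromethanesulfonyl)oxy]-4H-pyran-2-carboxylate
Product: 11 racemic 5-{1,1-bis[4-(benzyloxy)phenyl]-3-oxo-3-[2,4,6-tris(benzyloxy)phenyl]propan-2-yl}-4-oxo-4H-pyran-2-carboxylic acid, via racemic methyl ester 10 (not isolated)
Conditions: Pd2(dba)3 (2.5 mol%), XPhos, K3PO4, PhMe, 90 °C; then LiOH, THF/H2O, 0 °C; 1 M HCl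
Reagents that add atoms: lithium hydroxide, [Li+].[OH-]
Why: Buchwald–Hartwig-type ketone α-arylation (oxidative addition of zerovalent palladium into the pyranonyl triflate, coupling with the potassium enolate at the only enolisable carbon, reductive elimination) should form the Cα–pyranone bond once, since the hindered product enolate resists a second arylation; Cα arises racemic by design, and the activated pyranone ester is then saponified by LiOH at 0 °C without opening the ring.

Step 7
Reactants: 11 racemic 5-{1,1-bis[4-(benzyloxy)phenyl]-3-oxo-3-[2,4,6-tris(benzyloxy)phenyl]propan-2-yl}-4-oxo-4H-pyran-2-carboxylic acid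
Product: 12 5-{(2R)-1,1-bis[4-(benzyloxy)phenyl]-3-oxo-3-[2,4,6-tris(benzyloxy)phenyl]propan-2-yl}-4-oxo-4H-pyran-2-carboxylic acid
Conditions: preparative chiral SFC, amylose tris(3,5-dimethylphenylcarbamate) phase, CO2/MeOH with 0.1% HCO2H, 35 °C
Reagents that add atoms: none
Why: Chromatographic resolution on a polysaccharide chiral stationary phase separates the enantiomers without any reagent that could enolise the ketone, so Cα is obtained in the (R) form here, and the (S) acid is racemised through its enolate with DBU and fed back.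

Step 8
Reactants: 12 5-{(2R)-1,1-bis[4-(benzyloxy)phenyl]-3-oxo-3-[2,4,6-tris(benzyloxy)phenyl]propan-2-yl}-4-oxo-4H-pyran-2-carboxylic acid
Product: 14 (R)-2-[6-(2-diazoacetyl)-4-oxo-4H-pyran-3-yl]-3,3-bis[4-(benzyloxy)phenyl]-1-[2,4,6-tris(benzyloxy)phenyl]propan-1-one, via acid chloride 13 (not isolated)
Conditions: (COCl)2, DMF (cat.), CH2Cl2, 0 → 25 °C; then TMSCHN2 (2.5 equiv), THF/MeCN, 0 °C
Reagents that add atoms: (trimethylsilyl)diazomethane, C[Si](C)(C)C=[N+]=[N-]
Why: Acid chloride formation under Vilsmeier catalysis followed by C-acylation of (trimethylsilyl)diazomethane with loss of the silyl group (Arndt–Eistert-type diazo ketone synthesis) runs without amine base, so the acidic Cα–H is not touched, and the silylated reagent is the safer substitute for diazomethane.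

Step 9
Reactants: 15 ethyl formate, 16 dibromomethane
Product: 20 (triisopropylsilyloxy)acetylene, via dibromomethyllithium 17 (not isolated), via lithium 2,2-dibromoethenolate 18 (not isolated), via lithium ethynolate 19 (not isolated)
Conditions: lithium 2,2,6,6-tetramethylpiperidide (2.2 equiv), THF, −78 °C; n-BuLi, −78 → 25 °C; i-Pr3SiCl, 0 → 25 °C
Reagents that add atoms: chlorotriisopropylsilane, CC(C)[Si](Cl)(C(C)C)C(C)C
Why: Kowalski ester homologation, in which 17 adds to the formate, loss of ethoxide and deprotonation give 18, bromine–lithium exchange triggers a carbenoid 1,2-hydrogen shift to 19, and the bulky chlorosilane silylates the ynolate at oxygen and not at carbon.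

Step 10
Reactants: 14 (R)-2-[6-(2-diazoacetyl)-4-oxo-4H-pyran-3-yl]-3,3-bis[4-(benzyloxy)phenyl]-1-[2,4,6-tris(benzyloxy)phenyl]propan-1-one, 20 (triisopropylsilyloxy)acetylene
Product: 25 (R)-2-[5-hydroxy-4-oxo-7-(triisopropylsilyloxy)-4H-chromen-3-yl]-3,3-bis[4-(benzyloxy)phenyl]-1-[2,4,6-tris(benzyloxy)phenyl]propan-1-one, via pyranonyl ketene 21 (not isolated), via siloxycyclobutenone 22 (not isolated), via dienylketene 23 (not isolated), via cyclohexadienone tautomer 24 (not isolated)
Conditions: 20 (3 equiv), hν (420 nm LEDs), ClCH2CH2Cl, 25 °C; then 80 °C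
Reagents that add atoms: none
Why: Visible light excites only the diazo ketone, which loses N2 with 1,2-shift of the pyranonyl group (Wolff rearrangement) to give ketene 21; the electron-rich terminal carbon of 20 attacks the ketene carbonyl carbon in a [2+2] cycloaddition to cyclobutenone 22, which on warming opens by 4π electrocyclic cleavage to dienylketene 23, closes by 6π electrocyclization onto pyranone C-5 to dienone 24 and tautomerises to the phenol. This is the Danheiser benzannulation in its unsaturated diazo ketone/siloxyalkyne form, with the C-5=C-6 enol-ether double bond of the pyranone playing the vinyl part. Ring A is closed by the thermal six-electron electrocyclization that forms C-5–C-4a, after C-8a–C-8 (Wolff shift) and C-8–C-7 and C-6–C-5 (cycloaddition) are in place. No stereocenter is created, and Cα is left alone because the medium is neutral, aprotic and never above 80 °C. Regiochemistry is fixed by the polarity of the siloxyalkyne (the ketene carbon becomes C-5 with its free hydroxyl hydrogen-bonded to C-4=O, the siloxy carbon becomes C-7) and by the fact that the only carbon next to the ketene-bearing pyranone C-6 is C-5. Irradiation at 420 nm keeps the ortho-benzyloxyaryl ketone and the pyranone in their ground states, which should shut off δ-hydrogen abstraction and pyranone photorearrangement, and excess 20 should outrun ketene dimerisation.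

Step 11
Reactants: 25 (R)-2-[5-hydroxy-4-oxo-7-(triisopropylsilyloxy)-4H-chromen-3-yl]-3,3-bis[4-(benzyloxy)phenyl]-1-[2,4,6-tris(benzyloxy)phenyl]propan-1-one
Product: 26 (R)-2-(5,7-dihydroxy-4-oxo-4H-chromen-3-yl)-3,3-bis[4-(benzyloxy)phenyl]-1-[2,4,6-tris(benzyloxy)phenyl]propan-1-one
Conditions: HF·pyridine, THF, 0 → 25 °C
Reagents that add atoms: none
Why: Fluoride-driven cleavage of the aryl silyl ether, driven by the strong Si–F bond, under slightly acidic conditions that leave the benzyl ethers and Cα unchanged.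

Step 12
Reactants: 26 (R)-2-(5,7-dihydroxy-4-oxo-4H-chromen-3-yl)-3,3-bis[4-(benzyloxy)phenyl]-1-[2,4,6-tris(benzyloxy)phenyl]propan-1-one
Product: 27 (R)-2-(5,7-dihydroxy-4-oxo-4H-chromen-3-yl)-3,3-bis(4-hydroxyphenyl)-1-(2,4,6-trihydroxyphenyl)propan-1-one (CNP0106875.1)
Conditions: H2 (1 atm), 10% Pd/C, EtOAc/MeOH, 25 °C
Reagents that add atoms: none
Why: Palladium-catalysed hydrogenolysis of the five aryl benzyl ethers under neutral conditions, in which the 3-substituted chromone double bond and the hindered aryl ketone should be reduced far more slowly, so the (R) centre is carried unchanged into the target.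

Compound list
1 | 2',4',6'-trihydroxyacetophenone | CC(=O)c1c(O)cc(O)cc1O | starting material
2 | 1-[2,4,6-tris(benzyloxy)phenyl]ethan-1-one | CC(=O)c1c(OCc2ccccc2)cc(OCc2ccccc2)cc1OCc1ccccc1 | intermediate
3 | 4-(benzyloxy)benzaldehyde | O=Cc1ccc(OCc2ccccc2)cc1 | starting material
4 | (E)-3-[4-(benzyloxy)phenyl]-1-[2,4,6-tris(benzyloxy)phenyl]prop-2-en-1-one | O=C(/C=C/c1ccc(OCc2ccccc2)cc1)c1c(OCc2ccccc2)cc(OCc2ccccc2)cc1OCc1ccccc1 | intermediate
5 | [4-(benzyloxy)phenyl]boronic acid | OB(O)c1ccc(OCc2ccccc2)cc1 | starting material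
6 | 3,3-bis[4-(benzyloxy)phenyl]-1-[2,4,6-tris(benzyloxy)phenyl]propan-1-one | O=C(CC(c1ccc(OCc2ccccc2)cc1)c1ccc(OCc2ccccc2)cc1)c1c(OCc2ccccc2)cc(OCc2ccccc2)cc1OCc1ccccc1 | intermediate
7 | comenic acid (5-hydroxy-4-oxo-4H-pyran-2-carboxylic acid) | O=C(O)c1cc(=O)c(O)co1 | starting material
8 | methyl 5-hydroxy-4-oxo-4H-pyran-2-carboxylate | COC(=O)c1cc(=O)c(O)co1 | intermediate
9 | methyl 4-oxo-5-[(trifluoromethanesulfonyl)oxy]-4H-pyran-2-carboxylate | COC(=O)c1cc(=O)c(OS(=O)(=O)C(F)(F)F)co1 | intermediate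
10 | racemic methyl 5-{1,1-bis[4-(benzyloxy)phenyl]-3-oxo-3-[2,4,6-tris(benzyloxy)phenyl]propan-2-yl}-4-oxo-4H-pyran-2-carboxylate | O=C(c1c(OCc2ccccc2)cc(OCc2ccccc2)cc1OCc1ccccc1)C(c1coc(C(=O)OC)cc1=O)C(c1ccc(OCc2ccccc2)cc1)c1ccc(OCc2ccccc2)cc1 | intermediate
11 | racemic 5-{1,1-bis[4-(benzyloxy)phenyl]-3-oxo-3-[2,4,6-tris(benzyloxy)phenyl]propan-2-yl}-4-oxo-4H-pyran-2-carboxylic acid | O=C(c1c(OCc2ccccc2)cc(OCc2ccccc2)cc1OCc1ccccc1)C(c1coc(C(=O)O)cc1=O)C(c1ccc(OCc2ccccc2)cc1)c1ccc(OCc2ccccc2)cc1 | intermediate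
12 | 5-{(2R)-1,1-bis[4-(benzyloxy)phenyl]-3-oxo-3-[2,4,6-tris(benzyloxy)phenyl]propan-2-yl}-4-oxo-4H-pyran-2-carboxylic acid | O=C(c1c(OCc2ccccc2)cc(OCc2ccccc2)cc1OCc1ccccc1)[C@@H](c1coc(C(=O)O)cc1=O)C(c1ccc(OCc2ccccc2)cc1)c1ccc(OCc2ccccc2)cc1 | intermediate
13 | 5-{(2R)-1,1-bis[4-(benzyloxy)phenyl]-3-oxo-3-[2,4,6-tris(benzyloxy)phenyl]propan-2-yl}-4-oxo-4H-pyran-2-carbonyl chloride | O=C(c1c(OCc2ccccc2)cc(OCc2ccccc2)cc1OCc1ccccc1)[C@@H](c1coc(C(Cl)=O)cc1=O)C(c1ccc(OCc2ccccc2)cc1)c1ccc(OCc2ccccc2)cc1 | intermediate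
14 | (R)-2-[6-(2-diazoacetyl)-4-oxo-4H-pyran-3-yl]-3,3-bis[4-(benzyloxy)phenyl]-1-[2,4,6-tris(benzyloxy)phenyl]propan-1-one | O=C(c1c(OCc2ccccc2)cc(OCc2ccccc2)cc1OCc1ccccc1)[C@@H](c1coc(C(=O)C=[N+]=[N-])cc1=O)C(c1ccc(OCc2ccccc2)cc1)c1ccc(OCc2ccccc2)cc1 | intermediate
15 | ethyl formate | CCOC=O | starting material
16 | dibromomethane | BrCBr | starting material
17 | dibromomethyllithium | [Li]C(Br)Br | intermediate
18 | lithium 2,2-dibromoethenolate | [Li+].[O-]C=C(Br)Br | intermediate
19 | lithium ethynolate | [Li+].[O-]C#C | intermediate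
20 | (triisopropylsilyloxy)acetylene | C#CO[Si](C(C)C)(C(C)C)C(C)C | intermediate
21 | (R)-3,3-bis[4-(benzyloxy)phenyl]-2-[4-oxo-6-(2-oxoethenyl)-4H-pyran-3-yl]-1-[2,4,6-tris(benzyloxy)phenyl]propan-1-one | O=C(c1c(OCc2ccccc2)cc(OCc2ccccc2)cc1OCc1ccccc1)[C@@H](c1coc(C=C=O)cc1=O)C(c1ccc(OCc2ccccc2)cc1)c1ccc(OCc2ccccc2)cc1 | intermediate
22 | (2R)-3,3-bis[4-(benzyloxy)phenyl]-2-{4-oxo-6-[4-oxo-2-(triisopropylsilyloxy)cyclobut-2-en-1-yl]-4H-pyran-3-yl}-1-[2,4,6-tris(benzyloxy)phenyl]propan-1-one, both epimers at the cyclobutene carbon | O=C(c1c(OCc2ccccc2)cc(OCc2ccccc2)cc1OCc1ccccc1)[C@@H](c1coc(C2C(=O)C=C2O[Si](C(C)C)(C(C)C)C(C)C)cc1=O)C(c1ccc(OCc2ccccc2)cc1)c1ccc(OCc2ccccc2)cc1 | intermediate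
23 | (2R)-3,3-bis[4-(benzyloxy)phenyl]-2-{4-oxo-6-[4-oxo-2-(triisopropylsilyloxy)buta-1,3-dien-1-yl]-4H-pyran-3-yl}-1-[2,4,6-tris(benzyloxy)phenyl]propan-1-one, alkene geometry not fixed | O=C(c1c(OCc2ccccc2)cc(OCc2ccccc2)cc1OCc1ccccc1)[C@@H](c1coc(C=C(O[Si](C(C)C)(C(C)C)C(C)C)C=C=O)cc1=O)C(c1ccc(OCc2ccccc2)cc1)c1ccc(OCc2ccccc2)cc1 | intermediate
24 | (2R)-3,3-bis[4-(benzyloxy)phenyl]-2-[4,5-dioxo-7-(triisopropylsilyloxy)-4a,5-dihydro-4H-chromen-3-yl]-1-[2,4,6-tris(benzyloxy)phenyl]propan-1-one, both epimers at C-4a | O=C(c1c(OCc2ccccc2)cc(OCc2ccccc2)cc1OCc1ccccc1)[C@@H](C1=COC2=CC(O[Si](C(C)C)(C(C)C)C(C)C)=CC(=O)C2C1=O)C(c1ccc(OCc2ccccc2)cc1)c1ccc(OCc2ccccc2)cc1 | intermediate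
25 | (R)-2-[5-hydroxy-4-oxo-7-(triisopropylsilyloxy)-4H-chromen-3-yl]-3,3-bis[4-(benzyloxy)phenyl]-1-[2,4,6-tris(benzyloxy)phenyl]propan-1-one | O=C(c1c(OCc2ccccc2)cc(OCc2ccccc2)cc1OCc1ccccc1)[C@@H](c1coc2cc(O[Si](C(C)C)(C(C)C)C(C)C)cc(O)c2c1=O)C(c1ccc(OCc2ccccc2)cc1)c1ccc(OCc2ccccc2)cc1 | intermediate
26 | (R)-2-(5,7-dihydroxy-4-oxo-4H-chromen-3-yl)-3,3-bis[4-(benzyloxy)phenyl]-1-[2,4,6-tris(benzyloxy)phenyl]propan-1-one | O=C(c1c(OCc2ccccc2)cc(OCc2ccccc2)cc1OCc1ccccc1)[C@@H](c1coc2cc(O)cc(O)c2c1=O)C(c1ccc(OCc2ccccc2)cc1)c1ccc(OCc2ccccc2)cc1 | intermediate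
27 | (R)-2-(5,7-dihydroxy-4-oxo-4H-chromen-3-yl)-3,3-bis(4-hydroxyphenyl)-1-(2,4,6-trihydroxyphenyl)propan-1-one (CNP0106875.1) | O=C(c1c(O)cc(O)cc1O)[C@@H](c1coc2cc(O)cc(O)c2c1=O)C(c1ccc(O)cc1)c1ccc(O)cc1 | target

Total step count: 12. Longest linear sequence: 9 steps (steps 1, 2, 3, 6, 7, 8, 10, 11 and 12).

Steps most likely to fail

Step 10 is the riskiest. The ketene may be consumed before ring A closes, by dimerisation or by acylating the product phenol. Nitrogen loss may also proceed through a free acyl carbene that inserts into benzylic C–H bonds, or residual excitation of the aryl ketone may start hydrogen abstraction. The fallback sets out from 14 and returns at 25, and it generates the same ketene in the dark without a carbene. Silver-catalysed Wolff rearrangement of 14 in aqueous dioxane (PhCO2Ag, ultrasound, 25 °C; Arndt–Eistert homologation) should give the homologous pyranonylacetic acid F1. Oxalyl chloride converts it into the pyranonylacetyl chloride F2. Slow addition of i-Pr2NEt to F2 and 20 in toluene (25 → 80 °C, up to 110 °C if the cyclobutenone is slow to open) releases ketene 21 by dehydrochlorination, and the known ketene–ynol ether cascade through 22, 23 and 24 leads to 25. The CH2 hydrogens of F2 are far more acidic than Cα–H, so the hindered amine should not epimerise Cα.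

Step 6 comes second. Reductive elimination from a palladium enolate that carries the bulky β,β-diaryl branch may be slow, so that triflate cleavage or O-sulfonylation of the enolate takes over. The fallback sets out from 2 and 9 and returns at 10; it moves the palladium step to an unhindered carbon and makes the congested bond by cation chemistry. α-Arylation of the methyl ketone 2 with 9 under the same catalyst should give the pyranonylmethyl ketone F3. TMSOTf/Et3N converts it into its trimethylsilyl enol ether F4. Sc(OTf)3-catalysed SN1 alkylation (Mukaiyama-type) of F4 with the stabilised cation from bis[4-(benzyloxy)phenyl]methanol F5, itself made from 3 and 4-(benzyloxy)phenylmagnesium bromide, installs the diarylmethyl group and gives 10, which is saponified as in the second operation of step 6.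

Step 12 comes third. Hydrogen may add to the chromone C-2=C-3 bond once the benzyl groups are gone, or hydrogenolysis may stall at the two hindered ortho benzyl ethers. The fallback sets out from 26 and returns at 27: BCl3 with pentamethylbenzene as cation scavenger in CH2Cl2 at −78 °C cleaves aryl benzyl ethers without hydrogen, helped at the ortho positions by chelation to the ketone, and the low temperature protects Cα. It makes no compound outside the list (none F0).

Further compounds
F1 | step 10 | 2-(5-{(2R)-1,1-bis[4-(benzyloxy)phenyl]-3-oxo-3-[2,4,6-tris(benzyloxy)phenyl]propan-2-yl}-4-oxo-4H-pyran-2-yl)acetic acid | O=C(c1c(OCc2ccccc2)cc(OCc2ccccc2)cc1OCc1ccccc1)[C@@H](c1coc(CC(=O)O)cc1=O)C(c1ccc(OCc2ccccc2)cc1)c1ccc(OCc2ccccc2)cc1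
F2 | step 10 | 2-(5-{(2R)-1,1-bis[4-(benzyloxy)phenyl]-3-oxo-3-[2,4,6-tris(benzyloxy)phenyl]propan-2-yl}-4-oxo-4H-pyran-2-yl)acetyl chloride | O=C(c1c(OCc2ccccc2)cc(OCc2ccccc2)cc1OCc1ccccc1)[C@@H](c1coc(CC(=O)Cl)cc1=O)C(c1ccc(OCc2ccccc2)cc1)c1ccc(OCc2ccccc2)cc1
F3 | step 6 | methyl 4-oxo-5-{2-oxo-2-[2,4,6-tris(benzyloxy)phenyl]ethyl}-4H-pyran-2-carboxylate | COC(=O)c1cc(=O)c(CC(=O)c2c(OCc3ccccc3)cc(OCc3ccccc3)cc2OCc2ccccc2)co1
F4 | step 6 | methyl 4-oxo-5-{2-[2,4,6-tris(benzyloxy)phenyl]-2-[(trimethylsilyl)oxy]ethenyl}-4H-pyran-2-carboxylate | COC(=O)c1cc(=O)c(C=C(O[Si](C)(C)C)c2c(OCc3ccccc3)cc(OCc3ccccc3)cc2OCc2ccccc2)co1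
F5 | step 6 | bis[4-(benzyloxy)phenyl]methanol | OC(c1ccc(OCc2ccccc2)cc1)c1ccc(OCc2ccccc2)cc1
F0 | step 12 | none | none
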